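**Plan**

1. The target is (6R)-α-zeacarotene, (6R)-7′,8′-dihydro-ε,ψ-carotene (carotenoid numbering throughout). The first cut is C15=C15′ (Wittig), giving (6R)-α-retinal and an acyclic C20 phosphonium salt; the salt is cut at C11′=C12′ (Horner–Wadsworth–Emmons) into farnesal and a C5 phosphonate.
2. α-Retinal is cut at C14–C15 and C13–CH3 (methylalumination and hydroxymethylation of a C13≡C14 alkyne), then at C10–C11 and C9–CH3, which is the key cut.
3. Feature that allows the key step: the E-trisubstituted alkene C9=C10 with its C9 methyl lies between the C7=C8 alkene on ring carbon C6 of the trimethylcyclohexene ring and the C10–C11 single bond. It is therefore the product of syn addition of methyl (to C9) and an alkenyl group (to C10) across a terminal C9≡C10 alkyne.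
4. Forward: no ring is formed, since the trimethylcyclohexene ring comes intact from (R)-α-ionone. The chain is joined in the order C9≡C10 alkyne, then C9–CH3 with C10–C11, then C13–CH3 with C14–C15, and last C15=C15′ with the separately made farnesol-derived half.
5. Stereochemistry: C6 (R), the only stereocentre, is bought with (R)-α-ionone and carried through under conditions chosen not to deprotonate it. 9E and 13E come from syn carbometalation with stereoretentive trapping, 11E from the bromoenyne, 5′E and 9′E from farnesol, 13′E from the phosphonate, 11′E from the olefination, and 15E from the Wittig reaction followed by thermal isomerisation.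

Key step: step 4

Remark on the chemistry: (R)-α-ionone is assumed to be purchasable in enantiomerically pure form; all polyenes are handled under inert gas with exclusion of light.

**Route**

Step 1
Reactants: 1 (R)-α-ionone
Product: 5 (6R)-6-[(1E)-but-1-en-3-yn-1-yl]-1,5,5-trimethylcyclohex-1-ene, via lithium dienolate 2 (not isolated), via dienyl diethyl phosphate 3 (not isolated), via lithium acetylide 4 (not isolated)
Conditions: LiN(i-Pr)2 (1.05 equiv), THF, −78 °C; ClP(O)(OEt)2, −78 °C to rt; transferred into LiN(i-Pr)2 (2.3 equiv), THF, −78 °C to rt; H2O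
Reagents that add atoms: none
Why: Kinetic deprotonation of the methyl group at −78 °C, O-phosphorylation of the cross-conjugated enolate and amide-induced elimination of diethyl phosphate (conversion of a methyl ketone into a terminal alkyne by enol phosphate elimination) should deliver the enyne, while the hindered base and the low temperature leave the tertiary C6–H and hence the R centre alone.

Step 2
Reactants: 6 acetylene
Product: 7 (E)-1-bromo-2-iodoethene
Conditions: C2H2 gas passed into iodine monobromide, 48% aq HBr, 0 °C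
Reagents that add atoms: iodine monobromide, BrI
Why: Electrophilic addition of iodine monobromide to the triple bond through a bridged iodonium ion is anti (halogenation of an alkyne), so the dihaloethene should form as the E isomer.

Step 3
Reactants: 8 ethynyltrimethylsilane; 7 (E)-1-bromo-2-iodoethene
Product: 11 [(3E)-4-bromobut-3-en-1-yn-1-yl]trimethylsilane, via lithium silylacetylide 9 (not isolated), via alkynylzinc bromide 10 (not isolated)
Conditions: n-BuLi, THF, −78 °C; ZnBr2, −78 to 0 °C; 7 (1.2 equiv), Pd(PPh3)4 (2 mol %), THF, 0 °C to rt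
Reagents that add atoms: none
Why: In this Negishi alkynylzinc–alkenyl halide coupling zerovalent palladium inserts into the carbon–iodine bond much faster than into the carbon–bromine bond, so one alkynyl group should enter with retention of the E geometry and the bromide stays for the key step.

Step 4
Reactants: 5 (6R)-6-[(1E)-but-1-en-3-yn-1-yl]-1,5,5-trimethylcyclohex-1-ene; 12 trimethylaluminium; 11 [(3E)-4-bromobut-3-en-1-yn-1-yl]trimethylsilane
Product: 14 trimethyl{(3E,5E,7E)-6-methyl-8-[(1R)-2,6,6-trimethylcyclohex-2-en-1-yl]octa-3,5,7-trien-1-yn-1-yl}silane, via dienylalane 13 (not isolated)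
Conditions: Me3Al (2 equiv), Cp2ZrCl2 (0.25 equiv), ClCH2CH2Cl, rt; volatiles removed under vacuum; 11, ZnCl2 (0.5 equiv), Pd(PPh3)4 (5 mol %), THF, rt
Reagents that add atoms: trimethylaluminium, C[Al](C)C
Why: A methylzirconium–aluminium species formed from Me3Al and Cp2ZrCl2 (tetravalent zirconium) adds methyl and aluminium across the C9≡C10 triple bond of 5 through a four-centre syn transition state, methyl going to the internal carbon C9 and aluminium to the terminal carbon C10, to give dienylalane 13. Zerovalent palladium inserts into the carbon–bromine bond of 11, the dienyl group passes from aluminium by way of zinc to the alkenylpalladium bromide, and reductive elimination forms C10–C11 with retention at both alkenes. The closest known reaction type is zirconium-catalysed carboalumination of terminal alkynes and conjugated enynes followed by palladium-catalysed Negishi coupling of the alkenylalane with an alkenyl halide. No ring is closed and no stereocentre is created; the two new skeletal bonds are C9–CH3 and C10–C11, the 9E geometry follows from syn addition plus stereoretentive coupling, and the 11E geometry is that of 11. The step needs methyl delivery to the internal alkyne carbon, which the terminal position of the alkyne next to the C7=C8 alkene secures, and reaction at the alkyne only, which holds because the trisubstituted ring alkene is inert to carboalumination. Neither base nor carbonyl group is present, so the doubly allylic C6–H is not at risk and the silylalkyne survives as the handle for the next chain extension.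

Step 5
Reactants: 14 trimethyl{(3E,5E,7E)-6-methyl-8-[(1R)-2,6,6-trimethylcyclohex-2-en-1-yl]octa-3,5,7-trien-1-yn-1-yl}silane
Product: 15 (6R)-1,5,5-trimethyl-6-[(1E,3E,5E)-3-methylocta-1,3,5-trien-7-yn-1-yl]cyclohex-1-ene
Conditions: K2CO3, MeOH/THF, rt, dark; used at once
Reagents that add atoms: none
Why: Methoxide-mediated cleavage of the alkynyl carbon–silicon bond (protodesilylation of a trimethylsilylalkyne) is mild enough to leave the triene, the ring alkene and the C6 centre unchanged.

Step 6
Reactants: 15 (6R)-1,5,5-trimethyl-6-[(1E,3E,5E)-3-methylocta-1,3,5-trien-7-yn-1-yl]cyclohex-1-ene; 12 trimethylaluminium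
Product: 18 (6R)-α-retinol [(2E,4E,6E,8E)-3,7-dimethyl-9-[(1R)-2,6,6-trimethylcyclohex-2-en-1-yl]nona-2,4,6,8-tetraen-1-ol], via tetraenylalane 16 (not isolated), via lithium alkenylaluminate 17 (not isolated)
Conditions: Me3Al (2 equiv), Cp2ZrCl2 (0.5 equiv), ClCH2CH2Cl, rt; volatiles removed under vacuum; hexane, n-BuLi, 0 °C; (CH2O)n, THF, rt; H2O
Reagents that add atoms: trimethylaluminium, C[Al](C)C; paraformaldehyde (as formaldehyde units), C=O
Why: A second zirconium-catalysed syn methylalumination puts methyl on C13 and aluminium on C14, and the derived lithium aluminate adds to formaldehyde with retention (carboalumination followed by hydroxymethylation of the alkenylaluminate), which should give the 13E allylic alcohol.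

Step 7
Reactants: 18 (6R)-α-retinol
Product: 19 (6R)-α-retinal [(2E,4E,6E,8E)-3,7-dimethyl-9-[(1R)-2,6,6-trimethylcyclohex-2-en-1-yl]nona-2,4,6,8-tetraenal]
Conditions: MnO2 (activated, excess), CH2Cl2, rt, dark
Reagents that add atoms: none
Why: Allylic alcohol oxidation on the surface of MnO2 is neutral and stops at the conjugated aldehyde, so the 13E geometry, the isolated ring alkene and the C6 centre should be preserved.

Step 8
Reactants: 20 (2E,6E)-farnesol
Product: 21 (2E,6E)-farnesal
Conditions: MnO2 (activated, excess), CH2Cl2, rt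
Reagents that add atoms: none
Why: Allylic alcohol oxidation by MnO2 converts only the allylic CH2OH group and should keep the 2E geometry and both isolated trisubstituted alkenes.

Step 9
Reactants: 21 (2E,6E)-farnesal; 22 ethyl (2E)-4-(diethoxyphosphoryl)-3-methylbut-2-enoate
Product: 24 ethyl (2E,4E,6E,10E)-3,7,11,15-tetramethylhexadeca-2,4,6,10,14-pentaenoate, via lithiated phosphonate 23 (not isolated)
Conditions: 22, n-BuLi, THF/DMPU, −78 °C; 21, −78 to 0 °C
Reagents that add atoms: none
Why: Horner–Wadsworth–Emmons olefination through the phosphorus-bearing carbon of the lithiated vinylogous phosphonate should form the new disubstituted alkene C11′=C12′ as the E isomer and keep the 2E geometry of the reagent, a minor 2Z isomer being removable by chromatography.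

Step 10
Reactants: 24 ethyl (2E,4E,6E,10E)-3,7,11,15-tetramethylhexadeca-2,4,6,10,14-pentaenoate
Product: 25 (2E,4E,6E,10E)-3,7,11,15-tetramethylhexadeca-2,4,6,10,14-pentaen-1-ol
Conditions: i-Bu2AlH (2.2 equiv), CH2Cl2, −78 °C; aq potassium sodium tartrate
Reagents that add atoms: none
Why: Reduction of the conjugated ester by i-Bu2AlH at low temperature is a 1,2-reduction (ester to allylic alcohol) that leaves the polyene untouched.

Step 11
Reactants: 25 (2E,4E,6E,10E)-3,7,11,15-tetramethylhexadeca-2,4,6,10,14-pentaen-1-ol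
Product: 26 [(2E,4E,6E,10E)-3,7,11,15-tetramethylhexadeca-2,4,6,10,14-pentaen-1-yl]triphenylphosphonium bromide
Conditions: PPh3·HBr, MeOH, rt, dark
Reagents that add atoms: triphenylphosphine hydrobromide, [Br-].[PH+](c1ccccc1)(c1ccccc1)c1ccccc1
Why: Acid-promoted ionisation of the allylic alcohol to a delocalised polyenyl cation and capture by triphenylphosphine at the unhindered primary terminus (phosphonium salt formation from an allylic alcohol) should give the fully conjugated Wittig salt without touching the two isolated alkenes.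

Step 12
Reactants: 26 [(2E,4E,6E,10E)-3,7,11,15-tetramethylhexadeca-2,4,6,10,14-pentaen-1-yl]triphenylphosphonium bromide; 19 (6R)-α-retinal
Product: 29 (6R)-α-zeacarotene [(6R)-7′,8′-dihydro-ε,ψ-carotene], via phosphorus ylide 27 (not isolated), via 15Z isomer 28 (not isolated)
Conditions: NaN(SiMe3)2, THF, −78 °C; 19, −78 °C to rt; aqueous work-up; crude product in heptane, reflux, N2, dark
Reagents that add atoms: none
Why: Wittig olefination of the polyenal by the preformed semi-stabilised polyenyl ylide forms C15=C15′ as an E/Z mixture without exposing the aldehyde to free base, and because a cis bond at the unsubstituted central position is the least stable in a carotenoid chain, heating should convert the 15Z share into the all-E target with C6 unchanged.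

**Compound list**

1 | (R)-α-ionone, (3E)-4-[(1R)-2,6,6-trimethylcyclohex-2-en-1-yl]but-3-en-2-one | CC(=O)/C=C/[C@H]1C(C)=CCCC1(C)C | starting material
2 | lithium (3E)-4-[(1R)-2,6,6-trimethylcyclohex-2-en-1-yl]buta-1,3-dien-2-olate | C=C(O[Li])/C=C/[C@H]1C(C)=CCCC1(C)C | intermediate
3 | diethyl (3E)-4-[(1R)-2,6,6-trimethylcyclohex-2-en-1-yl]buta-1,3-dien-2-yl phosphate | C=C(OP(=O)(OCC)OCC)/C=C/[C@H]1C(C)=CCCC1(C)C | intermediate
4 | {(3E)-4-[(1R)-2,6,6-trimethylcyclohex-2-en-1-yl]but-3-en-1-yn-1-yl}lithium | [Li]C#C/C=C/[C@H]1C(C)=CCCC1(C)C | intermediate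
5 | (6R)-6-[(1E)-but-1-en-3-yn-1-yl]-1,5,5-trimethylcyclohex-1-ene | C#C/C=C/[C@H]1C(C)=CCCC1(C)C | intermediate
6 | acetylene | C#C | starting material
7 | (E)-1-bromo-2-iodoethene | Br/C=C/I | intermediate
8 | ethynyltrimethylsilane | C#C[Si](C)(C)C | starting material
9 | [(trimethylsilyl)ethynyl]lithium | [Li]C#C[Si](C)(C)C | intermediate
10 | bromo[(trimethylsilyl)ethynyl]zinc | Br[Zn]C#C[Si](C)(C)C | intermediate
11 | [(3E)-4-bromobut-3-en-1-yn-1-yl]trimethylsilane | C[Si](C)(C)C#C/C=C/Br | intermediate
12 | trimethylaluminium | C[Al](C)C | starting material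
13 | dimethyl{(1E,3E)-2-methyl-4-[(1R)-2,6,6-trimethylcyclohex-2-en-1-yl]buta-1,3-dien-1-yl}alane | C[Al](C)/C=C(C)/C=C/[C@H]1C(C)=CCCC1(C)C | intermediate
14 | trimethyl{(3E,5E,7E)-6-methyl-8-[(1R)-2,6,6-trimethylcyclohex-2-en-1-yl]octa-3,5,7-trien-1-yn-1-yl}silane | C[Si](C)(C)C#C/C=C/C=C(C)/C=C/[C@H]1C(C)=CCCC1(C)C | intermediate
15 | (6R)-1,5,5-trimethyl-6-[(1E,3E,5E)-3-methylocta-1,3,5-trien-7-yn-1-yl]cyclohex-1-ene | C#C/C=C/C=C(C)/C=C/[C@H]1C(C)=CCCC1(C)C | intermediate
16 | dimethyl{(1E,3E,5E,7E)-2,6-dimethyl-8-[(1R)-2,6,6-trimethylcyclohex-2-en-1-yl]octa-1,3,5,7-tetraen-1-yl}alane | C[Al](C)/C=C(C)/C=C/C=C(C)/C=C/[C@H]1C(C)=CCCC1(C)C | intermediate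
17 | lithium butyl(dimethyl){(1E,3E,5E,7E)-2,6-dimethyl-8-[(1R)-2,6,6-trimethylcyclohex-2-en-1-yl]octa-1,3,5,7-tetraen-1-yl}aluminate | [Li+].CCCC[Al-](C)(C)/C=C(C)/C=C/C=C(C)/C=C/[C@H]1C(C)=CCCC1(C)C | intermediate
18 | (6R)-α-retinol, (2E,4E,6E,8E)-3,7-dimethyl-9-[(1R)-2,6,6-trimethylcyclohex-2-en-1-yl]nona-2,4,6,8-tetraen-1-ol | OC/C=C(C)/C=C/C=C(C)/C=C/[C@H]1C(C)=CCCC1(C)C | intermediate
19 | (6R)-α-retinal, (2E,4E,6E,8E)-3,7-dimethyl-9-[(1R)-2,6,6-trimethylcyclohex-2-en-1-yl]nona-2,4,6,8-tetraenal | O=C/C=C(C)/C=C/C=C(C)/C=C/[C@H]1C(C)=CCCC1(C)C | intermediate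
20 | (2E,6E)-farnesol | CC(C)=CCC/C(C)=C/CC/C(C)=C/CO | starting material
21 | (2E,6E)-farnesal | CC(C)=CCC/C(C)=C/CC/C(C)=C/C=O | intermediate
22 | ethyl (2E)-4-(diethoxyphosphoryl)-3-methylbut-2-enoate | CCOC(=O)/C=C(C)/CP(=O)(OCC)OCC | starting material
23 | ethyl (2E)-4-(diethoxyphosphoryl)-4-lithio-3-methylbut-2-enoate | CCOC(=O)/C=C(C)/C([Li])P(=O)(OCC)OCC | intermediate
24 | ethyl (2E,4E,6E,10E)-3,7,11,15-tetramethylhexadeca-2,4,6,10,14-pentaenoate | CC(C)=CCC/C(C)=C/CC/C(C)=C/C=C/C(C)=C/C(=O)OCC | intermediate
25 | (2E,4E,6E,10E)-3,7,11,15-tetramethylhexadeca-2,4,6,10,14-pentaen-1-ol | CC(C)=CCC/C(C)=C/CC/C(C)=C/C=C/C(C)=C/CO | intermediate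
26 | [(2E,4E,6E,10E)-3,7,11,15-tetramethylhexadeca-2,4,6,10,14-pentaen-1-yl]triphenylphosphonium bromide | CC(C)=CCC/C(C)=C/CC/C(C)=C/C=C/C(C)=C/C[P+](c1ccccc1)(c1ccccc1)c1ccccc1.[Br-] | intermediate
27 | [(2E,4E,6E,10E)-3,7,11,15-tetramethylhexadeca-2,4,6,10,14-pentaen-1-ylidene]triphenylphosphorane | CC(C)=CCC/C(C)=C/CC/C(C)=C/C=C/C(C)=C/C=P(c1ccccc1)(c1ccccc1)c1ccccc1 | intermediate
28 | (6R,15Z)-7′,8′-dihydro-ε,ψ-carotene | CC(C)=CCC/C(C)=C/CC/C(C)=C/C=C/C(C)=C/C=C\C=C(C)\C=C\C=C(C)\C=C\[C@H]1C(C)=CCCC1(C)C | intermediate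
29 | (6R)-α-zeacarotene, (6R)-7′,8′-dihydro-ε,ψ-carotene, all-E | CC(C)=CCC/C(C)=C/CC/C(C)=C/C=C/C(C)=C/C=C/C=C(C)/C=C/C=C(C)/C=C/[C@H]1C(C)=CCCC1(C)C | target

**Count and risks**

Total step count: 12. Longest linear sequence: 7 steps (steps 2, 3, 4, 5, 6, 7, 12, from acetylene); from (R)-α-ionone the sequence is 6 steps (1, 4, 5, 6, 7, 12).

Steps most likely to fail:

Step 1. The amide base may remove the tertiary, doubly allylic C6–H in competition with methyl deprotonation and phosphate elimination, which would erode the enantiomeric purity or move the ring double bond into conjugation. The fallback sets out from 1 and returns at 5. Haloform cleavage of the methyl ketone with aqueous NaOCl at 0 °C would give (2E)-3-[(1R)-2,6,6-trimethylcyclohex-2-en-1-yl]prop-2-enoic acid F1. LiAlH4 in Et2O at 0 °C would reduce it to (2E)-3-[(1R)-2,6,6-trimethylcyclohex-2-en-1-yl]prop-2-en-1-ol F2, and MnO2 in CH2Cl2 would give (2E)-3-[(1R)-2,6,6-trimethylcyclohex-2-en-1-yl]prop-2-enal F3. CBr4 and PPh3 (Corey–Fuchs reaction) would give (6R)-6-[(1E)-4,4-dibromobuta-1,3-dien-1-yl]-1,5,5-trimethylcyclohex-1-ene F4. n-BuLi (2 equiv) in THF at −78 °C followed by water would then return to 5 through acetylide 4, the base being consumed by fast bromine–lithium exchange and not by deprotonation at C6.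

Step 6. The light-sensitive conjugated terminal trienyne may oligomerise or be carbometalated only in part, and the alkenylaluminate may be protonated before it captures formaldehyde. The fallback sets out from 15 and returns at 18, attaching C15 first and the C13 methyl afterwards. Deprotonation of 15 with n-BuLi in THF at −78 °C and addition to (CH2O)n would give (4E,6E,8E)-7-methyl-9-[(1R)-2,6,6-trimethylcyclohex-2-en-1-yl]nona-4,6,8-trien-2-yn-1-ol F5. Hydroxyl-directed anti hydroalumination with NaAlH2(OCH2CH2OMe)2 in THF at 0 °C and iodinolysis with iodine at −78 °C would give (2Z,4E,6E,8E)-3-iodo-7-methyl-9-[(1R)-2,6,6-trimethylcyclohex-2-en-1-yl]nona-2,4,6,8-tetraen-1-ol F6. Me2CuLi in Et2O at 0 °C would replace iodine by methyl with retention and give 18 with the 13E geometry.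

Step 12. The ylide may add with little geometric control so that much of the material carries a 15Z bond, and the thermal isomerisation may stay incomplete or scramble other double bonds of the sensitive polyene. The fallback sets out from 25 and returns at 29, with 19 as the unchanged partner. MsCl, 2,4,6-collidine and LiCl in DMF at 0 °C would give (2E,4E,6E,10E)-1-chloro-3,7,11,15-tetramethylhexadeca-2,4,6,10,14-pentaene F7. NaP(O)(OEt)2 in THF at 0 °C to rt (Michaelis–Becker reaction) would give diethyl [(2E,4E,6E,10E)-3,7,11,15-tetramethylhexadeca-2,4,6,10,14-pentaen-1-yl]phosphonate F8. Deprotonation with KOt-Bu in THF at −30 °C and addition of 19 (Horner–Wadsworth–Emmons olefination) should then form the C15=C15′ bond of 29 directly as the E isomer.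

**Further compounds**

F1 | step 1 | (2E)-3-[(1R)-2,6,6-trimethylcyclohex-2-en-1-yl]prop-2-enoic acid | OC(=O)/C=C/[C@H]1C(C)=CCCC1(C)C
F2 | step 1 | (2E)-3-[(1R)-2,6,6-trimethylcyclohex-2-en-1-yl]prop-2-en-1-ol | OC/C=C/[C@H]1C(C)=CCCC1(C)C
F3 | step 1 | (2E)-3-[(1R)-2,6,6-trimethylcyclohex-2-en-1-yl]prop-2-enal | O=C/C=C/[C@H]1C(C)=CCCC1(C)C
F4 | step 1 | (6R)-6-[(1E)-4,4-dibromobuta-1,3-dien-1-yl]-1,5,5-trimethylcyclohex-1-ene | BrC(Br)=C/C=C/[C@H]1C(C)=CCCC1(C)C
F5 | step 6 | (4E,6E,8E)-7-methyl-9-[(1R)-2,6,6-trimethylcyclohex-2-en-1-yl]nona-4,6,8-trien-2-yn-1-ol | OCC#C/C=C/C=C(C)/C=C/[C@H]1C(C)=CCCC1(C)C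
F6 | step 6 | (2Z,4E,6E,8E)-3-iodo-7-methyl-9-[(1R)-2,6,6-trimethylcyclohex-2-en-1-yl]nona-2,4,6,8-tetraen-1-ol | OC/C=C(I)/C=C/C=C(C)/C=C/[C@H]1C(C)=CCCC1(C)C
F7 | step 12 | (2E,4E,6E,10E)-1-chloro-3,7,11,15-tetramethylhexadeca-2,4,6,10,14-pentaene | CC(C)=CCC/C(C)=C/CC/C(C)=C/C=C/C(C)=C/CCl
F8 | step 12 | diethyl [(2E,4E,6E,10E)-3,7,11,15-tetramethylhexadeca-2,4,6,10,14-pentaen-1-yl]phosphonate | CC(C)=CCC/C(C)=C/CC/C(C)=C/C=C/C(C)=C/CP(=O)(OCC)OCC
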